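Colleague, you asked me for a quick number on Sunday's against Friday's and gave your hunch, which stands below as the forecast; I reckoned first from the earlier runs.

common to all: starting material 0.10 M
- south-east: partner 2 equiv (fed, over 8.0 h); protic impurity 0.030 M; free catalyst 1.9 mol%; temperature −25 °C; run made earlier; the fed solution adds 0.10 times the starting volume
- north: partner 2 equiv (fed, over 8.0 h); protic impurity 0.030 M; free catalyst 2.8 mol%; temperature −14 °C; run made earlier; the fed solution adds 0.10 times the starting volume
- north-west: partner 2 equiv (fed, over 8.0 h); protic impurity 0.030 M; free catalyst 3.7 mol%; temperature −25 °C; run made earlier; the fed solution adds 0.10 times the starting volume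
- Sunday's: partner 2.00 equiv; protic impurity 0.0300 M; free catalyst 1.5 mol%; temperature −20 °C; everything together at the start, the whole solution of partner included, so that from the start the volume is larger by 0.10 times the starting volume; time 20 h
- Friday's: partner 2.00 equiv (fed, over 8.0 h); protic impurity 0.0300 M; free catalyst 5.2 mol%; temperature −20 °C; the fed solution adds 0.10 times the starting volume; time 20 h

| run | time / h | product / % | starting material / % |
|---|---|---|---|
| south-east | 2.00 | 0 | 99.2 |
| south-east | 4.00 | 1.5 | 98.8 |
| south-east | 6.00 | 2.8 | 96.8 |
| south-east | 8.00 | 3.5 | 95.6 |
| south-east | 10.0 | 5.6 | 94.0 |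
| north | 2.00 | 1.7 | 96.4 |
| north | 4.00 | 7.6 | 91.6 |
| north | 6.00 | 15.6 | 83.9 |
| north | 8.00 | 23.1 | 77.2 |
| north | 10.0 | 29.7 | 69.9 |
| north-west | 0.833 | 0 | 99.8 |
| north-west | 1.50 | 0 | 100.5 |
| north-west | 3.00 | 1.4 | 98.7 |
| north-west | 5.00 | 3.5 | 95.0 |
| north-west | 10.0 | 11.0 | 88.8 |

(readings scatter by 0.5 percentage points)

- charges are per starting volume, the dose included; the dosed solution carries all of it
- the earlier runs were read with a standard deviation of 0.5 percentage points

- the winner by amount of product, in percent of the starting material charged; "neither" if no more than 2 percentage points parts them (Sunday's / Friday's / neither)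
- how much product is there at the end, in percent of the starting material charged: Sunday's
- how much product is there at the end, in percent of the starting material charged: Friday's

After the silent start of the fed runs, I read the fall of c(starting material) as a pseudo-first-order decay with constant k, so I integrated that one rate: after a lag, exp(−k(t − lag)) of the charge remains, and I counted the rest as product. From the late readings, north gave 0.0451 /h and north-west gave 0.0151 /h. South-east gave 0.00830 /h at the same temperature as north-west, and k went with the loading: the ratio of constants read 1.82 against 1.95 for the loadings. Per unit of loading, north therefore read 3.94 times north-west.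

Interpolating the logarithm to −20 °C, a fraction 0.455 of the way up, I got 0.0114 /h: the loading constant, the first-order constant of starting material for Sunday's loading at that temperature. Sunday's had its partner in from the start, so I counted no lag, and 20 h gave 20.4%. For Friday's I scaled the constant by loading to 0.0396 /h. Its feed brought 0.0250 M/h of partner, which matched the protic impurity after 1.20 h, so I reckoned 52.5%.

The forecast said Friday's, with 20% for Sunday's and 49% for Friday's, holding that “rate scales roughly with catalyst”. My figure for Friday's stood 3.5 points above its figure.

The flasks gave 20.1% for Sunday's and 55.5% for Friday's, so Friday's won, and my Friday's figure stood 3 points below.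

    partner + free catalyst → catalyst intermediate A (k = 61.6 /M/h, Ea = 44.0 kJ/mol)
    partner + protic impurity → quenched reagent (k = 46.7 /M/h, Ea = 36.0 kJ/mol)
    catalyst intermediate A ⇌ catalyst intermediate B (K = 4.20, k = 2.33 /h, Ea = 81.0 kJ/mol, ΔH = 5.00 kJ/mol)
    catalyst intermediate C → free catalyst + product (k = 2.99 /h, Ea = 67.0 kJ/mol)
    starting material + catalyst intermediate B → catalyst intermediate C (k = 26.1 /M/h, Ea = 57.0 kJ/mol)
    (constants at −20 °C)

For a repeat of Sunday's at −5 °C, all amounts and the time held, I reckoned 77.3% with the loading constant and the same warming ratio; that flask gave 79.7%. In Friday's, the half-lives by the forward steps alone were 0.30 h for catalyst intermediate A, 0.27 h for catalyst intermediate B with the other concentrations as charged, and 0.23 h for catalyst intermediate C, the longest 1.28 times the shortest. At 20.0 h, Friday's catalyst stood spread over catalyst intermediate A at 31.3%, catalyst intermediate C at 15.8%, free catalyst at 7.72% and the largest share, catalyst intermediate B, at 45.2%.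

(The data are simulated from invented constants, noise included.)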